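**Retrosynthetic overview**
1. Ring D is closed last: the C18=C19 enol-lactone double bond comes from an intramolecular vinylogous aldol condensation of a butenolide γ-CH2 (ring E, bought as a unit) with a C13 aldehyde.
2. Key bond C16–C17: the butenolide β-carbon is used as a nucleophile (a β-acylvinyl, homoenolate-type anion masked as a 4-metallo-2-silyloxyfuran) toward the C16 aldehyde, so two natively electrophilic carbons are joined; a chiral catalyst sets 16R.
3. Ring C: the C8–C14 bond by hydrogen-atom-transfer radical 6-exo cyclisation of an 8-methylidene 4-oxo-enoate (sets C8 and C14); the C13 ketone is then homologated by one carbon (C19).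
4. The oxo-enoate is the methyl ketone from side-chain degradation of (−)-sclareol (rings A/B with C5, C9, C10) condensed with ethyl glyoxylate.
5. Ring order: A/B (chiral pool) → C → E attached → D.

Assumption: locants are C1–C10 (rings A/B), C11–C14 (ring C; C14 is the methyl carbon of the sclareol-derived methyl ketone), ring D = C13–C19H=C18–C17–C16H(OAc)–C15H2–C14, ring E = O–C18, C17=C20H, C21=O; α/β mean below/above the plane of the usual drawing; the bromofuranone building block is taken as a catalogue item.

**Step 1**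
Reactants: 1 (−)-sclareol [(13R)-labd-14-ene-8α,13-diol]
Product: 2 8α-hydroxy methyl ketone 4-[(1R,2R,4aS,8aS)-2-hydroxy-2,5,5,8a-tetramethyldecahydronaphthalen-1-yl]butan-2-one
Conditions: KMnO4, acetone–H2O, 0 °C → rt
Reagents that add atoms: none
Why: Permanganate oxidative cleavage of the vinyl carbinol (classical side-chain degradation) excises the two vinyl carbons and leaves C13 as the methyl ketone with its own oxygen, while the ring stereocentres of sclareol (5α-H, 8α-OH/8β-Me, 9α-H, 10β-Me) are untouched.

**Step 2**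
Reactants: 2 8α-hydroxy methyl ketone
Product: 3 8-methylidene methyl ketone 4-[(1S,4aS,8aS)-5,5,8a-trimethyl-2-methylidenedecahydronaphthalen-1-yl]butan-2-one
Conditions: SOCl2, pyridine, CH2Cl2, −78 → 0 °C
Reagents that add atoms: none
Why: Chlorosulfite formation and pyridine-mediated E2 dehydration of the equatorial tertiary alcohol gives mainly the exocyclic alkene (no ring hydrogen is anti-periplanar to the equatorial C–O bond), and the minor endocyclic Δ7 isomer need not be removed because hydrogen-atom transfer in step 4 turns both into the same C8 radical.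

**Step 3**
Reactants: 3 8-methylidene methyl ketone; 4 ethyl glyoxylate
Product: 8 ethyl (E)-4-oxo-6-[(1S,4aS,8aS)-5,5,8a-trimethyl-2-methylidenedecahydronaphthalen-1-yl]hex-2-enoate, via lithium enolate 5 (not isolated), via lithium aldolate 6 (not isolated), via aldol mesylate 7 (not isolated)
Conditions: LiN(i-Pr)2, THF, −78 °C; 4; then MsCl, Et3N, −78 °C → rt
Reagents that add atoms: none
Why: Kinetic deprotonation at the methyl group, aldol addition to the non-enolisable glyoxylate, then mesylation and E1cB elimination (one-pot directed aldol condensation) give the (E)-4-oxo-2-enoate regioselectively and create no lasting stereocentre.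

**Step 4**
Reactants: 8 ethyl (E)-4-oxo-enoate
Product: 9 tricyclic keto ester (ring C closed; C13 ketone; 14β-CH2CO2Et arm; 5α-H 8β-Me 9α-H 10β-Me 14α-H)
Conditions: Fe(acac)3 (30 mol %), PhSiH3, EtOH–HOCH2CH2OH, 60 °C
Reagents that add atoms: none
Why: Metal-hydride hydrogen-atom-transfer radical cyclisation (Giese-type reductive olefin coupling): Markovnikov H-atom transfer to the 8-methylidene group gives the tertiary C8 radical, which closes ring C by 6-exo attack on the ester β-carbon C14 from the α face opposite the axial 10β-methyl (hence 8β-Me and trans B/C fusion), while the planar s-cis enone in a chair-like transition state places the CH2CO2Et arm equatorial (14β, 14α-H).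

**Step 5**
Reactants: 9 tricyclic keto ester
Product: 10 enol ether ester (13-methoxymethylidene analogue of 9; E/Z mixture)
Conditions: MeOCH2PPh3Cl, KN(SiMe3)2, THF, 0 °C → rt
Reagents that add atoms: (methoxymethyl)triphenylphosphonium chloride, COC[P+](c1ccccc1)(c1ccccc1)c1ccccc1.[Cl-]
Why: Wittig methoxymethylenation of the C13 ketone (one-carbon homologation) installs C19 as an enol ether that masks the later aldehyde, and the hindered ylide enolises the ketone only toward C12 so that C14 is not epimerised.

**Step 6**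
Reactants: 10 enol ether ester
Product: 11 enol ether aldehyde (C16 aldehyde)
Conditions: i-Bu2AlH, CH2Cl2, −78 °C; aq. potassium sodium tartrate
Reagents that add atoms: none
Why: Low-temperature i-Bu2AlH half-reduction of the ester stops at the aluminium hemiacetal and releases the C16 aldehyde on work-up, the enol ether being inert to hydride.

**Step 7**
Reactants: 12 4-bromofuran-2(5H)-one
Product: 13 4-bromo-2-(triisopropylsilyloxy)furan
Conditions: i-Pr3SiOTf, Et3N, CH2Cl2, 0 °C
Reagents that add atoms: triisopropylsilyl trifluoromethanesulfonate, CC(C)[Si](C(C)C)(C(C)C)OS(=O)(=O)C(F)(F)F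
Why: Soft enolisation and O-silylation (silyloxyfuran formation) removes the acidic γ-hydrogens and the electrophilic enoate of the butenolide so that its β-carbon can be metallated.

**Step 8**
Reactants: 11 enol ether aldehyde; 13 4-bromo-2-(triisopropylsilyloxy)furan
Product: 18 (16R)-acetate carrying the 5-(triisopropylsilyloxy)furan-3-yl group on C16 (enol ether intact), via furyllithium 14 (not isolated), via furylzinc chloride 15 (not isolated), via butyl furyl zinc 16 (not isolated), via zinc alkoxide 17 (not isolated)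
Conditions: 13, n-BuLi, t-BuOMe, −78 °C; ZnCl2; n-BuLi; Et2NCH2CH2NEt2; (−)-MIB [(2S)-3-exo-morpholinoisoborneol] (10 mol %), 11, 0 °C; then Ac2O, 4-(dimethylamino)pyridine (cat.)
Reagents that add atoms: acetic anhydride, CC(=O)OC(C)=O
Why: Proposed new method: bromine–lithium exchange (as for 3-bromofuran) and transmetallation give a 4-zincio-2-silyloxyfuran, which is a butenolide β-anion (homoenolate-type d3) equivalent, so the aldehyde carbon C16 and the butenolide β-carbon C17, both natively electrophilic, are joined, the amino-alcohol zinc catalyst delivering the furyl group to the Si face of the aldehyde (the sense of its known alkyl- and arylzinc additions) to set 16R (16α-O) under catalyst control before the zinc alkoxide is acetylated in the flask; the closest known reaction type is the MIB-catalysed asymmetric addition of aryl- and heteroaryl(butyl)zinc reagents, made from the bromides, to aldehydes.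

**Step 9**
Reactants: 18 (16R)-acetate
Product: 19 aldehyde–butenolide (13α-CHO 13β-H; 4-substituted furan-2(5H)-one on C16)
Conditions: 1 M HCl, THF, 0 °C → rt
Reagents that add atoms: water, O
Why: Acid hydrolysis cleaves the silyl ketene acetal (protonation at C18 gives the conjugated 2(5H)-furanone) and the enol ether (C19 aldehyde), and C13 equilibrates through the enol to the equatorial aldehyde (13β-H) because the axial epimer would be syn-axial to the 8β-methyl.

**Step 10**
Reactants: 19 aldehyde–butenolide
Product: 20 target acetoxy ylidene-butenolide (CNP0193439.1)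
Conditions: pyrrolidine (30 mol %), AcOH (30 mol %), 4 Å molecular sieves, CH2Cl2, 35 °C
Reagents that add atoms: none
Why: Amine-catalysed intramolecular vinylogous aldol (Knoevenagel-type) condensation joins the butenolide γ-carbon C18 to the aldehyde carbon C19 and loses water, closing the seven-membered ring D with the only double-bond geometry the ring allows and without creating or disturbing a stereocentre.

**Compound list**
1 | (−)-sclareol, (13R)-labd-14-ene-8α,13-diol | C=C[C@](C)(O)CC[C@H]1[C@@](O)(C)CC[C@H]2C(C)(C)CCC[C@]12C | starting material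
2 | 4-[(1R,2R,4aS,8aS)-2-hydroxy-2,5,5,8a-tetramethyldecahydronaphthalen-1-yl]butan-2-one | CC(=O)CC[C@H]1[C@@](O)(C)CC[C@H]2C(C)(C)CCC[C@]12C | intermediate
3 | 4-[(1S,4aS,8aS)-5,5,8a-trimethyl-2-methylidenedecahydronaphthalen-1-yl]butan-2-one | CC(=O)CC[C@H]1C(=C)CC[C@H]2C(C)(C)CCC[C@]12C | intermediate
4 | ethyl glyoxylate | CCOC(=O)C=O | starting material
5 | lithium enolate of 3 (methyl side) | [Li]OC(=C)CC[C@H]1C(=C)CC[C@H]2C(C)(C)CCC[C@]12C | intermediate (not isolated)
6 | lithium aldolate (C15 epimers) | CCOC(=O)C(O[Li])CC(=O)CC[C@H]1C(=C)CC[C@H]2C(C)(C)CCC[C@]12C | intermediate (not isolated)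
7 | aldol mesylate (C15 epimers) | CCOC(=O)C(OS(C)(=O)=O)CC(=O)CC[C@H]1C(=C)CC[C@H]2C(C)(C)CCC[C@]12C | intermediate (not isolated)
8 | ethyl (E)-4-oxo-6-[(1S,4aS,8aS)-5,5,8a-trimethyl-2-methylidenedecahydronaphthalen-1-yl]hex-2-enoate | CCOC(=O)/C=C/C(=O)CC[C@H]1C(=C)CC[C@H]2C(C)(C)CCC[C@]12C | intermediate
9 | tricyclic keto ester: C13 ketone, 14β-CH2CO2Et, 8β-Me, trans-anti-trans A/B/C | CCOC(=O)C[C@@H]2C(=O)CC[C@H]1[C@@]2(C)CC[C@H]2C(C)(C)CCC[C@]12C | intermediate
10 | enol ether ester: 13-methoxymethylidene analogue of 9 (E/Z) | CCOC(=O)C[C@@H]2C(=COC)CC[C@H]1[C@@]2(C)CC[C@H]2C(C)(C)CCC[C@]12C | intermediate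
11 | enol ether aldehyde: 14β-CH2CHO (C16 aldehyde) | O=CC[C@@H]2C(=COC)CC[C@H]1[C@@]2(C)CC[C@H]2C(C)(C)CCC[C@]12C | intermediate
12 | 4-bromofuran-2(5H)-one | O=C1OCC(Br)=C1 | starting material
13 | 4-bromo-2-(triisopropylsilyloxy)furan | CC(C)[Si](C(C)C)(C(C)C)Oc1cc(Br)co1 | intermediate
14 | 5-(triisopropylsilyloxy)furan-3-yllithium | CC(C)[Si](C(C)C)(C(C)C)Oc1cc([Li])co1 | intermediate (not isolated)
15 | chloro[5-(triisopropylsilyloxy)furan-3-yl]zinc | CC(C)[Si](C(C)C)(C(C)C)Oc1cc([Zn]Cl)co1 | intermediate (not isolated)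
16 | butyl[5-(triisopropylsilyloxy)furan-3-yl]zinc | CCCC[Zn]c1coc(O[Si](C(C)C)(C(C)C)C(C)C)c1 | intermediate (not isolated)
17 | butylzinc (16R)-alkoxide of the furyl carbinol | CCCC[Zn]O[C@H](C[C@@H]2C(=COC)CC[C@H]1[C@@]2(C)CC[C@H]2C(C)(C)CCC[C@]12C)c1coc(O[Si](C(C)C)(C(C)C)C(C)C)c1 | intermediate (not isolated)
18 | (16R)-acetate with silyloxyfuran on C16 and 13-methoxymethylidene group | CC(=O)O[C@H](C[C@@H]2C(=COC)CC[C@H]1[C@@]2(C)CC[C@H]2C(C)(C)CCC[C@]12C)c1coc(O[Si](C(C)C)(C(C)C)C(C)C)c1 | intermediate
19 | aldehyde–butenolide: 13α-CHO (13β-H), (16R)-OAc, furan-2(5H)-on-4-yl on C16 | CC(=O)O[C@H](C[C@@H]2[C@@H](C=O)CC[C@H]1[C@@]2(C)CC[C@H]2C(C)(C)CCC[C@]12C)C1=CC(=O)OC1 | intermediate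
20 | target: 5α-H, 8β-Me, 9α-H, 10β-Me, 13β-H, 14α-H, 16α-OAc (16R) | CC(=O)O[C@@H]1C[C@@H]2[C@@H](C=C3OC(=O)C=C31)CC[C@H]1[C@@]2(C)CC[C@H]2C(C)(C)CCC[C@]12C | target

**Step count**
Total: 10 steps. Longest linear sequence: 9 steps (steps 1–6 and 8–10); step 7 is a one-step side branch.

**Three steps most likely to fail, each with a fallback**

Step 4 (radical ring-C closure: simple reduction, 7-endo closure or weak control at C8/C14 are the risks). The C8 radical can instead be made by photoredox fragmentation of an oxalate, which needs no alkene. This sets out from 2 (the tertiary alcohol is kept and step 2 is skipped). Aldol condensation with 4 as in step 3, but with 2.2 equiv LiN(i-Pr)2, gives the hydroxy oxo-enoate F1. Acylation with chloro N-phthalimidoyl oxalate (Et3N, 4-(dimethylamino)pyridine) gives the tert-alkyl N-phthalimidoyl oxalate F2. Ru(bpy)3(PF6)2 (1 mol %), Hantzsch ester, i-Pr2NEt·HBF4 and blue light then release two CO2 and phthalimide; the same tertiary radical cyclises 6-exo and the route is rejoined at 9.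

Step 8 (the zinc reagent may not form cleanly, may isomerise to the 5-metallo furan, or may add with poor selectivity). The C16–C17 bond is then made with a chromium reagent and C16 is set afterwards by a reagent-controlled reduction. From 11 and 12 (no silylation), CrCl2 (4 equiv) and NiCl2 (2 mol %) in DMF (Nozaki–Hiyama–Kishi coupling of the β-bromobutenolide, again a β-acylvinyl anion) give the C16-epimeric carbinol F3. Dess–Martin periodinane gives the 4-acylbutenolide ketone F4. (S)-2-Methyl-CBS-oxazaborolidine with catecholborane at −78 °C gives the (16R)-alcohol F5 (the butenolide acts as the large group). Ac2O/pyridine gives the acetate F6, and 1 M HCl/THF hydrolyses the enol ether so that the route is rejoined at 19.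

Step 10 (seven-membered ring closure may be slow, or attack may occur through the butenolide α-carbon). The ring is then closed as a Lewis-acid vinylogous Mukaiyama addition to an oxocarbenium ion. From 19, HC(OMe)3 and pyridinium p-toluenesulfonate give the dimethyl acetal F7. TBSOTf/Et3N (CH2Cl2, −78 → 0 °C) converts the butenolide into its 2-silyloxyfuran and ionises the acetal, and γ-selective cyclisation gives the 19-methoxy tetracycle F8. DBU then eliminates methanol (E1cB through the γ-hydrogen) to give 20.

**Further compounds**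
F1 | step 4 | hydroxy oxo-enoate (8α-OH analogue of 8) | CCOC(=O)/C=C/C(=O)CC[C@H]1[C@@](O)(C)CC[C@H]2C(C)(C)CCC[C@]12C
F2 | step 4 | tert-alkyl N-phthalimidoyl oxalate of F1 | CCOC(=O)/C=C/C(=O)CC[C@H]1[C@@](OC(=O)C(=O)ON3C(=O)c4ccccc4C3=O)(C)CC[C@H]2C(C)(C)CCC[C@]12C
F3 | step 8 | C16-epimeric carbinol (butenolide on C16; enol ether intact) | OC(C[C@@H]2C(=COC)CC[C@H]1[C@@]2(C)CC[C@H]2C(C)(C)CCC[C@]12C)C1=CC(=O)OC1
F4 | step 8 | C16 ketone (4-acylbutenolide) | O=C(C[C@@H]2C(=COC)CC[C@H]1[C@@]2(C)CC[C@H]2C(C)(C)CCC[C@]12C)C1=CC(=O)OC1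
F5 | step 8 | (16R)-alcohol | O[C@H](C[C@@H]2C(=COC)CC[C@H]1[C@@]2(C)CC[C@H]2C(C)(C)CCC[C@]12C)C1=CC(=O)OC1
F6 | step 8 | (16R)-acetate (butenolide; enol ether intact) | CC(=O)O[C@H](C[C@@H]2C(=COC)CC[C@H]1[C@@]2(C)CC[C@H]2C(C)(C)CCC[C@]12C)C1=CC(=O)OC1
F7 | step 10 | dimethyl acetal of 19 | CC(=O)O[C@H](C[C@@H]2[C@@H](C(OC)OC)CC[C@H]1[C@@]2(C)CC[C@H]2C(C)(C)CCC[C@]12C)C1=CC(=O)OC1
F8 | step 10 | 19-methoxy tetracycle (C18 and C19 epimers) | CC(=O)O[C@@H]1C[C@@H]2[C@@H](C(OC)C3OC(=O)C=C31)CC[C@H]1[C@@]2(C)CC[C@H]2C(C)(C)CCC[C@]12C
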